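A direct plan would brominate 5-hydroxyvanillin A1 beside the formyl group to give the bromo aldehyde A2, benzylate, homologate the aldehyde and add the acetyl group by Stille coupling,
and would build the pyrone last by a (3+3) annulation of the malonyl dichloride A3 with the silyl enol ether A4, then hydrogenolyse the tribenzyl ether A5.
The bromination that gives A2 would be its weakest step: each free position of A1 is ortho to one oxygen and para to another, so the regiochemistry on which all later steps rest would be left to chance.
The base-free pyrone closure would be the second: crude A3 beside an enolisable ketone, and HCl that could isomerise the enol ether A4, whose double bond alone fixes the ring substitution.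
The final hydrogenolysis of three benzyl ethers beside an aryl ketone and a pyrone would be the third, on the most precious material.
Some seven steps in between would only place an acetyl and a CH2 group on a ring that is bought.

Plan of the new route
The retrosynthesis cuts one bond of the core, pyrone C3–CH2, and behind it the CH2–C(O) bond of the side chain, the aryl–acetyl bond and two O–CH3 bonds.
The feature used: in the benzene ring the hydroxyl on C4 is para to C1, which carries the CH2 group, so the arene half is a p-quinone methide; pyrone C3, between the C2 carbonyl and the C4 enol, is its nucleophile.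
Order of rings: none is closed; the pyrone is bought as triacetic acid lactone and finished (acylation, ketoreductase) before it meets the benzene ring, instead of being closed last on it.
The benzene half comes from symmetric 3,4,5-trimethoxybenzaldehyde: its CH2NMe2 group directs the acetyl group to the only kind of ring C–H and later leaves to give the quinone methide, and the acetyl group directs BCl3 to the two methyl ethers that must go.
So no ring position is chosen by chance, no ring is closed on late material, no benzyl ether exists, and the core ring system appears only in the target.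

Key step: step 6

Remark on the chemistry: the union of a tetraketide pyrone with a p-quinone methide is taken as the likely biosynthetic origin of the C3–CH2 bond; the route does not depend on this assumption.

Step 1
Reactants: 1 4-hydroxy-6-methyl-2H-pyran-2-one (triacetic acid lactone)
Product: 3 4-hydroxy-6-(2-oxopropyl)-2H-pyran-2-one, via dilithiated pyrone 2 (not isolated)
Conditions: LiN(i-Pr)2 (2.3 equiv), THF, −78 → −30 °C; AcN(OMe)Me (1.2 equiv), −78 → 0 °C; 1 M HCl to pH 2
Reagents that add atoms: N-methoxy-N-methylacetamide CC(=O)N(C)OC; lithium diisopropylamide [Li+].CC(C)[N-]C(C)C (lithium appears in 2 only)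
Why: After the hydroxyl group the base removes a proton of the 6-methyl group, which is vinylogous to the lactone carbonyl, and this carbanion should be C-acylated by the Weinreb amide in a Claisen-type reaction whose chelated tetrahedral adduct keeps the more acidic product from quenching unreacted dianion.

Step 2
Reactants: 3 4-hydroxy-6-(2-oxopropyl)-2H-pyran-2-one
Product: 4 4-hydroxy-6-[(2S)-2-hydroxypropyl]-2H-pyran-2-one
Conditions: ketoreductase of Prelog selectivity (NADH-dependent alcohol dehydrogenase), NAD+ (cat.), i-PrOH (10 vol %), phosphate buffer pH 7.0, 30 °C; then pH 3, EtOAc extraction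
Reagents that add atoms: none
Why: Enzymatic ketone reduction by a ketoreductase should deliver hydride to the re face of the methyl ketone, which for a small methyl and a large CH2-pyrone substituent gives the (S)-carbinol, and it does so in water on the unprotected, ionised pyrone, where hydride reagents and chiral metal catalysts would have to cope with an acidic enol and a lactone.

Step 3
Reactants: 5 3,4,5-trimethoxybenzaldehyde
Product: 6 N,N-dimethyl-1-(3,4,5-trimethoxyphenyl)methanamine
Conditions: Me2NH (2 M in THF, 1.5 equiv), NaBH(OAc)3 (1.5 equiv), AcOH (1 equiv), ClCH2CH2Cl, rt; aq NaHCO3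
Reagents that add atoms: dimethylamine CNC
Why: In this reductive amination the iminium ion formed from the aldehyde and the secondary amine should be reduced by the acetoxyborohydride faster than the aldehyde itself.

Step 4
Reactants: 6 N,N-dimethyl-1-(3,4,5-trimethoxyphenyl)methanamine
Product: 8 1-{6-[(dimethylamino)methyl]-2,3,4-trimethoxyphenyl}ethan-1-one, via ortho-lithiated amine 7 (not isolated)
Conditions: n-BuLi (1.2 equiv), Et2O, 0 °C → rt; AcN(OMe)Me (1.5 equiv), −78 → 0 °C; aq NH4Cl
Reagents that add atoms: N-methoxy-N-methylacetamide CC(=O)N(C)OC; n-butyllithium [Li]CCCC (lithium appears in 7 only)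
Why: In this directed ortho-metalation the benzylic dimethylamino group and the neighbouring methoxy group together guide the base to C2, which by symmetry is the only kind of ring C–H present, and the aryllithium should be acylated only once because the chelated adduct of the Weinreb amide survives until the quench.

Step 5
Reactants: 8 1-{6-[(dimethylamino)methyl]-2,3,4-trimethoxyphenyl}ethan-1-one
Product: 9 1-{6-[(dimethylamino)methyl]-2,3-dihydroxy-4-methoxyphenyl}ethan-1-one hydrochloride
Conditions: BCl3 (1 M in CH2Cl2, 4.5 equiv), CH2Cl2, −78 °C → rt; MeOH, 0 °C, evaporation from MeOH; HCl (1.25 M in MeOH), Et2O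
Reagents that add atoms: hydrogen chloride Cl
Why: In this chelation-controlled ether cleavage BCl3 bound to the acetyl oxygen should reach the ortho methoxy group through a six-membered chelate and then the next one through a five-membered catechol borate, as is known for 2,3,4-trimethoxyaryl carbonyl compounds, while the remote methoxy group lacks this help and the amine is held as its BCl3 adduct and isolated as a hydrochloride that cannot form the quinone methide on storage.

Step 6
Reactants: 9 1-{6-[(dimethylamino)methyl]-2,3-dihydroxy-4-methoxyphenyl}ethan-1-one hydrochloride; 4 4-hydroxy-6-[(2S)-2-hydroxypropyl]-2H-pyran-2-one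
Product: 11 penicanesin D, via p-quinone methide 10 (not isolated)
Conditions: 9 added in portions to 4 (1.5 equiv), NaOAc (2.5 equiv), degassed H2O/1,4-dioxane 1:1, 90 °C, Ar; 1 M HCl to pH 3, EtOAc
Reagents that add atoms: none
Why: Acetate frees the amine of 9, whose phenolate–ammonium zwitterion (the oxygen on C4 is para to the CH2N carbon) should expel dimethylamine in a 1,6-elimination to give the p-quinone methide 10, and the pyronate of 4 then adds through C3 to the exocyclic methylene carbon in a 1,6-conjugate addition that restores the benzene ring. The closest known reaction type is the C-alkylation of cyclic 1,3-dicarbonyl compounds such as 4-hydroxycoumarins and 4-hydroxy-2-pyrones by phenolic Mannich bases or 4-hydroxybenzyl alcohols through quinone methides. No ring is closed and no stereocentre is made; the (S)-carbinol of 4 is a spectator, remote from the reacting atoms. The step needs C3- over O-alkylation, which the reversibility of the heteroatom adducts should secure: a pyronate oxygen, acetate or water bound to the 4-hydroxybenzyl carbon can be expelled again to 10, whereas the new C–C bond cannot, so the adducts should drain to 11. It needs 10 to meet the pyronate before it meets the phenols of the product or of unreacted 9, which the excess of 4 and the portionwise addition of 9 should secure, and it needs 10 not to be trapped from within, which should hold because the enol carbon of the ortho-acetyl group could reach the methylene carbon only in a 5-endo-trig closure and the ketone is held in a hydrogen bond by the neighbouring hydroxyl group.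

Compound list
1 | 4-hydroxy-6-methyl-2H-pyran-2-one (triacetic acid lactone) | Cc1cc(O)cc(=O)o1 | starting material
2 | dilithiated pyrone, lithium 6-(lithiomethyl)-2-oxo-2H-pyran-4-olate (not isolated) | [Li+].[Li+].[CH2-]c1cc([O-])cc(=O)o1 | intermediate
3 | 4-hydroxy-6-(2-oxopropyl)-2H-pyran-2-one | CC(=O)Cc1cc(O)cc(=O)o1 | intermediate
4 | 4-hydroxy-6-[(2S)-2-hydroxypropyl]-2H-pyran-2-one | O=c1cc(O)cc(C[C@H](C)O)o1 | intermediate
5 | 3,4,5-trimethoxybenzaldehyde | COc1cc(C=O)cc(OC)c1OC | starting material
6 | N,N-dimethyl-1-(3,4,5-trimethoxyphenyl)methanamine | COc1cc(CN(C)C)cc(OC)c1OC | intermediate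
7 | {2-[(dimethylamino)methyl]-4,5,6-trimethoxyphenyl}lithium (not isolated) | [Li]c1c(CN(C)C)cc(OC)c(OC)c1OC | intermediate
8 | 1-{6-[(dimethylamino)methyl]-2,3,4-trimethoxyphenyl}ethan-1-one | COc1cc(CN(C)C)c(C(C)=O)c(OC)c1OC | intermediate
9 | 1-{6-[(dimethylamino)methyl]-2,3-dihydroxy-4-methoxyphenyl}ethan-1-one hydrochloride | Cl.COc1cc(CN(C)C)c(C(C)=O)c(O)c1O | intermediate
10 | 3-acetyl-2-hydroxy-6-methoxy-4-methylidenecyclohexa-2,5-dien-1-one (p-quinone methide, not isolated) | C=C1C=C(OC)C(=O)C(O)=C1C(C)=O | intermediate
11 | penicanesin D, 3-[(2-acetyl-3,4-dihydroxy-5-methoxyphenyl)methyl]-4-hydroxy-6-[(2S)-2-hydroxypropyl]-2H-pyran-2-one | COc1cc(Cc2c(O)cc(C[C@H](C)O)oc2=O)c(C(C)=O)c(O)c1O | target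

Total step count: 6
Longest linear sequence: 4 steps (steps 3, 4, 5 and 6 from compound 5); the pyrone branch (steps 1 and 2) joins in step 6.

Steps most likely to fail

Step 6. The loss of dimethylamine may be too slow at a temperature that the catechol tolerates, or the quinone methide may be used up by self-condensation with the electron-rich phenols before the pyronate traps it. The fallback sets out from 8 (with 4 as partner) and comes back at 11; it joins the halves through a benzyl cation at the trimethyl ether stage and moves the demethylation to the end. Ethyl chloroformate (toluene, 0 → 60 °C) would exchange the benzylic amine of 8 for chloride, the usual dealkylation of a tertiary benzylamine, to give 1-[6-(chloromethyl)-2,3,4-trimethoxyphenyl]ethan-1-one F1. In hexafluoro-2-propanol at 40 °C, without base, F1 should ionise to the para-methoxy-stabilised benzyl cation and alkylate C3 of 4 in a Friedel–Crafts-type reaction to give 3-[(2-acetyl-3,4,5-trimethoxyphenyl)methyl]-4-hydroxy-6-[(2S)-2-hydroxypropyl]-2H-pyran-2-one F2; O-benzyl adducts should revert under the acid set free. The acetyl-directed BCl3 cleavage of step 5, run on F2, would then give 11.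

Step 1. The dianion may be acylated incompletely because it is poorly soluble and only moderately nucleophilic, or proton transfer from the acetamide may return 1. The fallback sets out from 1 (through its dianion 2) and comes back at 3; it forms the C–C bond by addition to an aldehyde instead of acyl substitution. Acetaldehyde (THF, −78 °C), the best class of electrophile for this dianion, should give racemic 4-hydroxy-6-(2-hydroxypropyl)-2H-pyran-2-one F3, and oxidation of the secondary alcohol with Dess–Martin periodinane (CH2Cl2/THF, rt) would give 3.

Step 2. No enzyme of the panel may turn over the ionised, partly enolised keto-pyrone at a useful rate, the enantioselectivity may be too low, or 3 may condense with itself during the incubation. The fallback sets out from 3 and comes back at 4; it replaces the asymmetric reduction by a resolution. NaBH4 (EtOH, 0 °C) would give the racemic alcohol, racemic 4-hydroxy-6-(2-hydroxypropyl)-2H-pyran-2-one F3. A kinetic resolution with lipase B of Candida antarctica and vinyl acetate (t-BuOMe/THF, rt) should then acetylate the (R)-enantiomer, as the empirical rule for lipases and methyl carbinols predicts, to give (2R)-1-(4-hydroxy-2-oxo-2H-pyran-6-yl)propan-2-yl acetate F4. The (S)-alcohol 4 would be left unreacted and separated by chromatography, at the cost of at most half of the material.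

Further compounds
F1 | step 6 | 1-[6-(chloromethyl)-2,3,4-trimethoxyphenyl]ethan-1-one | COc1cc(CCl)c(C(C)=O)c(OC)c1OC
F2 | step 6 | 3-[(2-acetyl-3,4,5-trimethoxyphenyl)methyl]-4-hydroxy-6-[(2S)-2-hydroxypropyl]-2H-pyran-2-one | COc1cc(Cc2c(O)cc(C[C@H](C)O)oc2=O)c(C(C)=O)c(OC)c1OC
F3 | step 1 | racemic 4-hydroxy-6-(2-hydroxypropyl)-2H-pyran-2-one | CC(O)Cc1cc(O)cc(=O)o1
F4 | step 2 | (2R)-1-(4-hydroxy-2-oxo-2H-pyran-6-yl)propan-2-yl acetate | O=c1cc(O)cc(C[C@@H](C)OC(C)=O)o1
A1 | direct plan | 5-hydroxyvanillin (3,4-dihydroxy-5-methoxybenzaldehyde) | COc1cc(C=O)cc(O)c1O
A2 | direct plan | 2-bromo-3,4-dihydroxy-5-methoxybenzaldehyde | COc1cc(C=O)c(Br)c(O)c1O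
A3 | direct plan | 2-{[2-acetyl-3,4-bis(benzyloxy)-5-methoxyphenyl]methyl}propanedioyl dichloride | COc1cc(CC(C(=O)Cl)C(=O)Cl)c(C(C)=O)c(OCc2ccccc2)c1OCc1ccccc1
A4 | direct plan | {[(4S)-4-(benzyloxy)pent-1-en-2-yl]oxy}trimethylsilane | C=C(O[Si](C)(C)C)C[C@H](C)OCc1ccccc1
A5 | direct plan | 3-{[2-acetyl-3,4-bis(benzyloxy)-5-methoxyphenyl]methyl}-6-[(2S)-2-(benzyloxy)propyl]-4-hydroxy-2H-pyran-2-one | COc1cc(Cc2c(O)cc(C[C@H](C)OCc3ccccc3)oc2=O)c(C(C)=O)c(OCc2ccccc2)c1OCc1ccccc1
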